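**Plan**

- Retrosynthesis: the A ring (C4a, C5–C8, C8a) is cut at C8–C8a and C4a–C5. Its alternating pattern (O1 on C8a, OH on C5 and C7, prenyl on C6 and C8) maps C5–C8 onto the four-carbon bis(silyloxy)diene of a 2,4-diprenyl acetoacetate. C4a=C8a is the enol-ether double bond of a 2-aryl-2,3-dihydropyran-4-one, with bromine on C4a as the leaving group for aromatisation.
- The bromo-pyranone is cut further at C4a–Br, at the chromene pyran ring (aryl propargyl ether) and at O1–C8a/C2–C3 (aryl aldehyde plus Danishefsky's diene). The diene goes back to methyl acetoacetate and two prenyl bromides.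
- Forward: the B-ring benzene is bought. The dihydropyranone (C ring) is made first by hetero-Diels–Alder reaction and brominated, the chromene pyran ring is closed thermally, and the A ring is closed last.
- Stereochemistry: C2 (S) is the only stereocentre. It is set by the BINOL–titanium catalyst in the hetero-Diels–Alder step and carried through under neutral or Lewis-acidic conditions.

Key step: step 9

Assumption: the (S)-BINOL–Ti(IV) catalyst is taken to deliver the diene to the Si face of the aryl aldehyde, the sense needed for (S)-C2; if a first run shows the opposite sense, (R)-BINOL is used and nothing else changes.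

**Route**

Step 1
Reactants: 1 4-hydroxybenzaldehyde; 2 3-chloro-3-methylbut-1-yne
Product: 3 4-[(2-methylbut-3-yn-2-yl)oxy]benzaldehyde
Conditions: K2CO3, KI (cat.), CuI (cat.), acetone, reflux
Reagents that add atoms: none
Why: Copper-assisted Williamson-type O-alkylation of the phenoxide with a tertiary propargylic chloride is the standard entry to aryl 1,1-dimethylpropargyl ethers and leaves the aldehyde alone.

Step 2
Reactants: 3 4-[(2-methylbut-3-yn-2-yl)oxy]benzaldehyde; 4 Danishefsky's diene
Product: 6 (S)-2-{4-[(2-methylbut-3-yn-2-yl)oxy]phenyl}-2,3-dihydro-4H-pyran-4-one, via silyl aldol adduct 5 (not isolated)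
Conditions: (S)-BINOL (20 mol%), Ti(OiPr)4 (10 mol%), 4 Å MS, toluene, 0 °C; then TFA (cat.), CH2Cl2, 0 °C
Reagents that add atoms: none
Why: Catalytic asymmetric hetero-Diels–Alder reaction by the Mukaiyama-aldol/cyclisation pathway, in which the chiral BINOL–Ti Lewis acid directs the diene terminus to the Si face of the aldehyde (C2 = S) and acid then closes 5 by oxa-Michael addition and loss of methanol without breaking the carbinol C–O bond.

Step 3
Reactants: 6 (S)-2-{4-[(2-methylbut-3-yn-2-yl)oxy]phenyl}-2,3-dihydro-4H-pyran-4-one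
Product: 7 (S)-5-bromo-2-{4-[(2-methylbut-3-yn-2-yl)oxy]phenyl}-2,3-dihydro-4H-pyran-4-one
Conditions: NBS (1.05 equiv), CH2Cl2, 0 °C, dark
Reagents that add atoms: N-bromosuccinimide, O=C1CCC(=O)N1Br
Why: Electrophilic α-bromination of a vinylogous ester: C5 is the nucleophilic enol-ether carbon and the oxocarbenium ion loses H-5, while the terminal alkyne and the para-blocked aryl ether are far less reactive towards NBS in an aprotic solvent. The chromene double bond does not yet exist, and C2 is not involved.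

Step 4
Reactants: 7 (S)-5-bromo-2-{4-[(2-methylbut-3-yn-2-yl)oxy]phenyl}-2,3-dihydro-4H-pyran-4-one
Product: 8 (S)-5-bromo-2-(2,2-dimethyl-2H-chromen-6-yl)-2,3-dihydro-4H-pyran-4-one
Conditions: 1,2-dichlorobenzene (degassed), 150 °C
Reagents that add atoms: none
Why: Thermal aryl propargyl ether Claisen rearrangement, then enolisation, 1,5-hydrogen shift and oxa-6π electrocyclisation, gives the 2,2-dimethyl-2H-chromene as a single isomer because both ortho positions are equivalent; the neutral conditions should leave the bromo-enone and the non-enolisable C2–H alone.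

Step 5
Reactants: 9 methyl acetoacetate; 10 prenyl bromide
Product: 11 methyl 7-methyl-3-oxooct-6-enoate
Conditions: NaH, THF, 0 °C; n-BuLi, 0 °C; 10 (1.0 equiv), 0 °C → rt; aq. HCl
Reagents that add atoms: none
Why: γ-Alkylation of the acetoacetate dianion, whose terminal carbanion is the more reactive site and takes the allylic bromide by SN2.

Step 6
Reactants: 11 methyl 7-methyl-3-oxooct-6-enoate; 10 prenyl bromide
Product: 12 methyl 7-methyl-2-(3-methylbut-2-en-1-yl)-3-oxooct-6-enoate
Conditions: NaH (1.0 equiv), THF, 0 °C; 10 (1.0 equiv), 0 °C → rt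
Reagents that add atoms: none
Why: Acetoacetic ester C-alkylation of the stabilised enolate with a reactive allylic bromide, with one equivalent of base and halide to hold back dialkylation; the new centre is racemic and later becomes sp2.

Step 7
Reactants: 12 methyl 7-methyl-2-(3-methylbut-2-en-1-yl)-3-oxooct-6-enoate
Product: 13 methyl 7-methyl-2-(3-methylbut-2-en-1-yl)-3-(trimethylsilyloxy)octa-2,6-dienoate
Conditions: TMSCl, Et3N, toluene, rt; filtration
Reagents that add atoms: chlorotrimethylsilane, C[Si](C)(C)Cl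
Why: Soft enolisation and O-silylation of the β-keto ester, the first stage of the usual two-stage preparation of 1,3-bis(silyloxy)dienes.

Step 8
Reactants: 13 methyl 7-methyl-2-(3-methylbut-2-en-1-yl)-3-(trimethylsilyloxy)octa-2,6-dienoate
Product: 14 1-methoxy-7-methyl-2-(3-methylbut-2-en-1-yl)-1,3-bis(trimethylsilyloxy)octa-1,3,6-triene
Conditions: LDA, THF, −78 °C; TMSCl, −78 °C → rt; used without purification
Reagents that add atoms: chlorotrimethylsilane, C[Si](C)(C)Cl
Why: LDA removes a γ-proton (C4) of the silyloxy enoate and TMSCl traps the extended dienolate on the ester oxygen to give the bis(silyloxy)diene; its double-bond geometries do not matter because both ends become aromatic carbons.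

Step 9
Reactants: 8 (S)-5-bromo-2-(2,2-dimethyl-2H-chromen-6-yl)-2,3-dihydro-4H-pyran-4-one; 14 1-methoxy-7-methyl-2-(3-methylbut-2-en-1-yl)-1,3-bis(trimethylsilyloxy)octa-1,3,6-triene
Product: 18 (2S)-2-(2,2-dimethyl-2H-chromen-6-yl)-5,7-dihydroxy-6,8-bis(3-methylbut-2-en-1-yl)-2,3-dihydro-4H-chromen-4-one (CNP0188949.1), via Michael adduct 15 (not isolated), via 4a-bromo enedione 16 (not isolated), via 7-O-silyl flavanone 17 (not isolated)
Conditions: 14 (1.05 equiv), 2,6-di-tert-butyl-4-methylpyridine (0.3 equiv), CH2Cl2, −78 °C; TMSOTf (0.3 equiv) added last, −78 → 0 °C; then Et3N (2 equiv), 0 °C; then aq. citric acid, THF, 0 °C → rt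
Reagents that add atoms: none
Why: Proposed new method: TMSOTf silylates the enone oxygen of 8, the CH terminus of 14 (its most nucleophilic carbon) adds to the oxocarbenium carbon that becomes C8a (vinylogous Mukaiyama–Michael) to give 15, and the silyl enol ether carbon that becomes C4a then attacks the silyl-activated ester carbon (Mukaiyama–Claisen acylation, a 6-(enolexo)-exo-trig closure of the carbocycle) with loss of MeOSiMe3 to give 16. Et3N then takes HBr out across C4a–C8a, the resulting dienone tautomerises to the hydrogen-bonded phenol 17, and dilute acid cleaves the remaining aryl silyl ether. The closest known chemistry is the benzannulation of 1,3-bis(silyloxy)dienes and ketene-acetal dienes with 1,3-dielectrophiles, haloquinones and chromones, together with the TMSOTf-mediated conjugate addition of silyl enolates to 2,3-dihydro-4H-pyran-4-ones. No lasting stereocentre is formed, since the centres made at C8, C8a and C4a are flattened on aromatisation and C2 only looks on. The regiochemistry needed (diene terminus to C8a, ester carbon to C4a) follows from the polarity of both partners, O1 sitting on the electrophilic carbon and bromine on the enol carbon, and the bromine keeps C4a free of hydrogen so that O1 is not lost by E1cB across C4a–C8a. Keeping C2 intact requires a short-lived cation and no C3 enolate, which the order of addition (Lewis acid last at −78 °C), the hindered pyridine buffer and the brief, cold amine treatment are meant to secure.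

**Compound list**

1 | 4-hydroxybenzaldehyde | O=Cc1ccc(O)cc1 | starting material
2 | 3-chloro-3-methylbut-1-yne | C#CC(C)(C)Cl | starting material
3 | 4-[(2-methylbut-3-yn-2-yl)oxy]benzaldehyde | O=Cc1ccc(OC(C)(C)C#C)cc1 | intermediate
4 | Danishefsky's diene, (E)-1-methoxy-3-(trimethylsilyloxy)buta-1,3-diene | CO/C=C/C(=C)O[Si](C)(C)C | starting material
5 | (S,E)-1-methoxy-5-{4-[(2-methylbut-3-yn-2-yl)oxy]phenyl}-5-(trimethylsilyloxy)pent-1-en-3-one | CO/C=C/C(=O)C[C@@H](c1ccc(OC(C)(C)C#C)cc1)O[Si](C)(C)C | intermediate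
6 | (S)-2-{4-[(2-methylbut-3-yn-2-yl)oxy]phenyl}-2,3-dihydro-4H-pyran-4-one | O=C1C[C@@H](c2ccc(OC(C)(C)C#C)cc2)OC=C1 | intermediate
7 | (S)-5-bromo-2-{4-[(2-methylbut-3-yn-2-yl)oxy]phenyl}-2,3-dihydro-4H-pyran-4-one | O=C1C[C@@H](c2ccc(OC(C)(C)C#C)cc2)OC=C1Br | intermediate
8 | (S)-5-bromo-2-(2,2-dimethyl-2H-chromen-6-yl)-2,3-dihydro-4H-pyran-4-one | O=C1C[C@@H](c2ccc3c(c2)C=CC(C)(C)O3)OC=C1Br | intermediate
9 | methyl acetoacetate | COC(=O)CC(C)=O | starting material
10 | prenyl bromide, 1-bromo-3-methylbut-2-ene | CC(C)=CCBr | starting material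
11 | methyl 7-methyl-3-oxooct-6-enoate | COC(=O)CC(=O)CCC=C(C)C | intermediate
12 | methyl 7-methyl-2-(3-methylbut-2-en-1-yl)-3-oxooct-6-enoate (racemic) | COC(=O)C(CC=C(C)C)C(=O)CCC=C(C)C | intermediate
13 | methyl 7-methyl-2-(3-methylbut-2-en-1-yl)-3-(trimethylsilyloxy)octa-2,6-dienoate (enol geometry not defined) | COC(=O)C(CC=C(C)C)=C(O[Si](C)(C)C)CCC=C(C)C | intermediate
14 | 1-methoxy-7-methyl-2-(3-methylbut-2-en-1-yl)-1,3-bis(trimethylsilyloxy)octa-1,3,6-triene (diene geometry not defined) | COC(O[Si](C)(C)C)=C(CC=C(C)C)C(O[Si](C)(C)C)=CCC=C(C)C | intermediate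
15 | methyl 4-[(6S)-3-bromo-6-(2,2-dimethyl-2H-chromen-6-yl)-4-(trimethylsilyloxy)-5,6-dihydro-2H-pyran-2-yl]-7-methyl-2-(3-methylbut-2-en-1-yl)-3-(trimethylsilyloxy)octa-2,6-dienoate (other centres undefined) | COC(=O)C(CC=C(C)C)=C(O[Si](C)(C)C)C(CC=C(C)C)C1O[C@H](c2ccc3c(c2)C=CC(C)(C)O3)CC(O[Si](C)(C)C)=C1Br | intermediate
16 | (2S)-4a-bromo-2-(2,2-dimethyl-2H-chromen-6-yl)-6,8-bis(3-methylbut-2-en-1-yl)-7-(trimethylsilyloxy)-2,3,8,8a-tetrahydro-4H-chromene-4,5(4aH)-dione (C4a, C8, C8a undefined) | CC(C)=CCC1C(O[Si](C)(C)C)=C(CC=C(C)C)C(=O)C2(Br)C(=O)C[C@@H](c3ccc4c(c3)C=CC(C)(C)O4)OC12 | intermediate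
17 | (2S)-2-(2,2-dimethyl-2H-chromen-6-yl)-5-hydroxy-6,8-bis(3-methylbut-2-en-1-yl)-7-(trimethylsilyloxy)-2,3-dihydro-4H-chromen-4-one | CC(C)=CCc1c(O[Si](C)(C)C)c(CC=C(C)C)c2c(c1O)C(=O)C[C@@H](c1ccc3c(c1)C=CC(C)(C)O3)O2 | intermediate
18 | (2S)-2-(2,2-dimethyl-2H-chromen-6-yl)-5,7-dihydroxy-6,8-bis(3-methylbut-2-en-1-yl)-2,3-dihydro-4H-chromen-4-one (CNP0188949.1) | CC(C)=CCc1c(O)c(CC=C(C)C)c2c(c1O)C(=O)C[C@@H](c1ccc3c(c1)C=CC(C)(C)O3)O2 | target

**Summary**

Total step count: 9. Longest linear sequence: 5 steps (steps 1, 2, 3, 4, 9 from 4-hydroxybenzaldehyde; equally steps 5, 6, 7, 8, 9 from methyl acetoacetate).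

Steps most likely to fail:

1. Step 9. Several processes could defeat it.
   - The sequence may stop after the Michael addition, because the ester carbon is a weak electrophile and C4a is hindered.
   - Bromine may be transferred from the α-bromo-β-dicarbonyl stage to unreacted silyl enol ether.
   - The pyran ring may open by β-elimination of O1 through the C8 enol.
   - The para-alkoxybenzylic C2–O1 bond may ionise under the Lewis acid and erode the optical purity.

   Fallback with known chemistry, the chalcone route, setting out from 3 and 10 and returning at 18: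
   - Heating 3 in N,N-diethylaniline (190 °C) gives 2,2-dimethyl-2H-chromene-6-carbaldehyde F1.
   - Commercial 2,4,6-trihydroxyacetophenone is C-prenylated twice with 10 (aq. KOH) to 1-[2,4,6-trihydroxy-3,5-bis(3-methylbut-2-en-1-yl)phenyl]ethan-1-one F2.
   - MOMCl/i-Pr2NEt converts F2 into 1-[2-hydroxy-4,6-bis(methoxymethoxy)-3,5-bis(3-methylbut-2-en-1-yl)phenyl]ethan-1-one F3; the hydrogen-bonded ortho hydroxyl stays free.
   - Claisen–Schmidt condensation of F3 with F1 (KOH, EtOH) gives (E)-3-(2,2-dimethyl-2H-chromen-6-yl)-1-[2-hydroxy-4,6-bis(methoxymethoxy)-3,5-bis(3-methylbut-2-en-1-yl)phenyl]prop-2-en-1-one F4.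
   - NaOAc in refluxing EtOH closes F4 by oxa-Michael addition to the racemic 5,7-bis(methoxymethoxy) flavanone F5.
   - HCl/MeOH removes the acetals to give the racemic flavanone F6.
   - The (S)-enantiomer 18 is separated from F6 by preparative HPLC on a chiral stationary phase.

2. Step 4. The heat may cost HBr or optical purity at the benzylic ether centre (through the transient para-hydroxybenzyl stage of the rearrangement or an enol-mediated ring opening), or the rearrangement may stay incomplete at the temperature the bromo-enone tolerates.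

   Fallback, closing the chromene before the pyranone exists, setting out from 3 and returning at 8:
   - Thermal rearrangement of the aldehyde itself (PhNEt2, 190 °C) gives 2,2-dimethyl-2H-chromene-6-carbaldehyde F1.
   - The BINOL–Ti hetero-Diels–Alder reaction of step 2 with 4 gives, through the silyl aldol adduct (S,E)-5-(2,2-dimethyl-2H-chromen-6-yl)-1-methoxy-5-(trimethylsilyloxy)pent-1-en-3-one F7, (S)-2-(2,2-dimethyl-2H-chromen-6-yl)-2,3-dihydro-4H-pyran-4-one F8.
   - α-Bromination of F8 with NBS in CH2Cl2 at −20 °C gives 8. This run is aprotic and free of nucleophiles so that the chromene double bond, which now competes with the enol-ether carbon, is spared.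

3. Step 2. The electron-rich aldehyde may react slowly and with poor facial selectivity, and the para-alkoxybenzylic carbinol carbon may partly racemise during the acid-induced ring closure.

   Fallback, a reagent-controlled boron aldol in place of the catalytic cycloaddition, setting out from 3 and returning at 6:
   - The diisopinocampheylboron enolate of (E)-4-methoxybut-3-en-2-one (Ipc2BCl, i-Pr2NEt, −78 °C; reagent antipode chosen for the S carbinol) adds to 3. After oxidative work-up this gives (S,E)-5-hydroxy-1-methoxy-5-{4-[(2-methylbut-3-yn-2-yl)oxy]phenyl}pent-1-en-3-one F9.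
   - PPTS in CH2Cl2 cyclises F9 with loss of methanol to 6.

Further compounds
F1 | step 9 | 2,2-dimethyl-2H-chromene-6-carbaldehyde | O=Cc1ccc2c(c1)C=CC(C)(C)O2
F2 | step 9 | 1-[2,4,6-trihydroxy-3,5-bis(3-methylbut-2-en-1-yl)phenyl]ethan-1-one | CC(=O)c1c(O)c(CC=C(C)C)c(O)c(CC=C(C)C)c1O
F3 | step 9 | 1-[2-hydroxy-4,6-bis(methoxymethoxy)-3,5-bis(3-methylbut-2-en-1-yl)phenyl]ethan-1-one | CC(=O)c1c(O)c(CC=C(C)C)c(OCOC)c(CC=C(C)C)c1OCOC
F4 | step 9 | (E)-3-(2,2-dimethyl-2H-chromen-6-yl)-1-[2-hydroxy-4,6-bis(methoxymethoxy)-3,5-bis(3-methylbut-2-en-1-yl)phenyl]prop-2-en-1-one | COCOc1c(CC=C(C)C)c(O)c(C(=O)/C=C/c2ccc3c(c2)C=CC(C)(C)O3)c(OCOC)c1CC=C(C)C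
F5 | step 9 | racemic 2-(2,2-dimethyl-2H-chromen-6-yl)-5,7-bis(methoxymethoxy)-6,8-bis(3-methylbut-2-en-1-yl)-2,3-dihydro-4H-chromen-4-one | COCOc1c(CC=C(C)C)c(OCOC)c2c(c1CC=C(C)C)OC(c1ccc3c(c1)C=CC(C)(C)O3)CC2=O
F6 | step 9 | racemic 2-(2,2-dimethyl-2H-chromen-6-yl)-5,7-dihydroxy-6,8-bis(3-methylbut-2-en-1-yl)-2,3-dihydro-4H-chromen-4-one | CC(C)=CCc1c(O)c(CC=C(C)C)c2c(c1O)C(=O)CC(c1ccc3c(c1)C=CC(C)(C)O3)O2
F7 | step 4 | (S,E)-5-(2,2-dimethyl-2H-chromen-6-yl)-1-methoxy-5-(trimethylsilyloxy)pent-1-en-3-one | CO/C=C/C(=O)C[C@@H](c1ccc2c(c1)C=CC(C)(C)O2)O[Si](C)(C)C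
F8 | step 4 | (S)-2-(2,2-dimethyl-2H-chromen-6-yl)-2,3-dihydro-4H-pyran-4-one | O=C1C[C@@H](c2ccc3c(c2)C=CC(C)(C)O3)OC=C1
F9 | step 2 | (S,E)-5-hydroxy-1-methoxy-5-{4-[(2-methylbut-3-yn-2-yl)oxy]phenyl}pent-1-en-3-one | CO/C=C/C(=O)C[C@H](O)c1ccc(OC(C)(C)C#C)cc1
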